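## The problem

Pyrrhoxanthin (24) is a chain of three rings joined only by unsaturated carbon. An acetoxycyclohexene (ring A) ends a conjugated enyne–tetraene; the tetraene ends as the (Z)-exocyclic alkene at C5 of a butenolide (ring B); and C3 of that lactone carries an (E)-vinyl link to an epoxycyclohexanol (ring C). The synthesis must therefore assemble six C=C bonds of defined geometry (five E, one Z) and one alkyne, and place four stereocentres. These are the acetoxy carbon of ring A (R), the carbinol carbon of ring C (S), and the two adjacent, fully substituted oxirane carbons of ring C, with the oxygen bridge on the face opposite the hydroxyl. The two O-bearing CH centres have the same spatial arrangement and can both come from one chiral ketone. The ring C carbinol, however, is 1,3 to the oxirane across a flexible ring and cannot be trusted to steer an oxidant to the anti face, so that face must be chosen by a reagent. The fragile groups are the vinyl oxirane (protic and Lewis acids), the secondary acetate that must survive beside a free secondary alcohol (no hydride, no alkoxide, no late protecting-group exchange), the electrophilic alkylidene lactone, and the polyene (light, oxygen). The feature that opens the route is that the oxirane spans the methyl-bearing and the chain-bearing carbon of ring C. If the vinyl arm is traced back to CH2OH, ring C becomes a 4-oxygenated 2,6,6-trimethylcyclohex-1-enylmethanol, a primary allylic alcohol on a tetrasubstituted alkene, which is the substrate class of the Ti(OiPr)4–tartrate epoxidation.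

## Retrosynthesis

**24 to 23 and 9.** The bond between C3 of ring B and the vinyl arm is cut last, giving bromo-alkylidenebutenolide 23 and hydroxy vinylstannane 9. The neighbouring cut at the exocyclic alkene of ring B would also be convergent, but its forward reaction uses a silyl triflate in the presence of the vinyl oxirane and ends with a desilylation beside the acetate. With the chosen cut the oxirane meets only a neutral Stille coupling, both halves already carry their final oxygen functions, and no protecting group is left on the pigment. The forward reaction must retain both alkene geometries and tolerate a free alcohol.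

**23 to 19 and 20.** The exocyclic C5=C bond of ring B is cut to polyenal 19 and purchasable 3-bromofuran-2(5H)-one 20. This uses the lactone ring as bought and leaves the bromine as the handle for the last coupling. The forward vinylogous aldol–elimination must attack through C5 of the furanone and give the Z alkene, which is the thermodynamically preferred isomer.

**19 to 17 and 18, then 17 to 14 and 15.** Two C=C bonds of the tetraene are cut by Wittig logic. The trisubstituted one comes from aldehyde 17 and the stabilised formyl ylide 18. The next disubstituted one comes from the ring A phosphonium salt 14 and the four-carbon aldehyde acetal 15. Both partners are purchasable and every step tolerates the acetate, which a route through ester reduction would not. The first forward Wittig reaction is expected to need an iodine equilibration to the all-E chain.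

**14 back to 3 and 10.** Salt 14 comes from 13 by acetylation, 13 from diol 12 by allylic substitution with PPh3·HBr, and 12 from silyl ether 11 by fluoride. The sp–sp2 bond of 11 is cut to enol triflate 3 and enynol 10. The trisubstituted enyne alkene is thereby bought with its geometry, and ring A branches from an intermediate that ring C also needs.

**9 back to 6.** Stannane 9 is the desilylated form of 8. The vinyl C=C of 8 is cut to aldehyde 7 and a one-carbon tin reagent, and 7 is the oxidation product of epoxy alcohol 6. Removing the silyl group at the stannane stage, before any acetate is present, avoids a selective deprotection at the end. The olefination must be E-selective on an α-quaternary epoxy aldehyde.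

**6 to 5 (key disconnection).** Both C–O bonds of the oxirane are cut to give allylic alcohol 5, which removes two fully substituted stereocentres and one ring in a single step. The alternative of epoxidising a later, chain-bearing intermediate would lose the directing hydroxymethyl group and expose other alkenes. The forward reaction must deliver oxygen anti to the C4 silyloxy group under catalyst control. The Ti(OiPr)4–tartrate catalyst takes achiral 1-cyclohexenylmethanols to the (1S,2S) epoxides with the L-(+) ester and to the (1R,2R) series with the D-(−) ester. Compound 6 is (1R,6R) in the same sense, so the D-(−) ester is specified; the natural ester would be expected to give the syn epimer.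

**5 back to 1.** The hydroxymethyl carbon is traced through ester 4 to a carbonylation of triflate 3. Triflate 3 comes from silyl ether 2 of (4R,6R)-actinol 1, whose ketone can enolise in only one direction. The C6 centre of 1 is erased on purpose; the C4 centre is the single source of the carbinol configuration in both end rings.

## Roads not taken

**Alternative 1:** Here ring B would be carried as a furan. The cut is at the lactone carbonyl and the C5–O bond: the 2-trimethylsilylfuran A1 is photo-oxygenated with singlet oxygen, and the endoperoxide collapses with silyl migration to the γ-hydroxybutenolide A2. A2 would then be dehydrated to the alkylidene lactone and joined through its vinyl iodide to a ring A polyene. Its merit is real: the lactone stays masked as a robust furan through basic and organometallic steps, the silyl group fixes which furan carbon becomes the carbonyl, and the last union would put no tin on the oxirane half. Its weak points for this target are the other oxidisable sites of A1. The 3-vinylfuran is itself a diene for singlet oxygen, and the trisubstituted iodoalkene can undergo an ene reaction. The dehydration of A2 must also choose both the direction and the Z geometry of the new alkene. A 2,3,5-trisubstituted furan must be built first, and the oxirane would still have to be made exactly as in the chosen plan, so this road adds steps without removing the key problem. The chosen plan sets a purchased lactone ring and an elimination that gives the thermodynamically preferred Z alkene against the better masking of Alternative 1.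

**Alternative 2:** Ring B would be closed from an acyclic (Z)-β-iodoenone A3 by carbonylation. CO insertion forms the bond from the α-carbon to the carbonyl, and the dienolate oxygen of the ketone captures the acylpalladium, giving the alkylidenebutenolide A4 with its exocyclic alkene in one step. This is better than the chosen plan in two respects: it needs no stoichiometric tin, and it makes the ring and the Z alkene catalytically from CO. Against it stand several difficulties. A stereodefined iodoenone that already carries the vinyl oxirane and a β,γ-unsaturated ketone prone to conjugation is hard to prepare. A zerovalent palladium catalyst would be used under CO with a free hydroxyl and a vinyl oxirane. And A4 carries only a short silyloxy dienyl arm, so oxidation and a further olefination would still be needed to reach ring A. The chosen plan offers a shorter, more convergent endgame, at the price of one Stille coupling.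

**Alternative 3:** This addresses the ring A chain. The C–CH3 bond and the adjacent sp2–sp2 bond are cut. In the forward step, Cp2ZrCl2-catalysed addition of AlMe3 across the terminal alkyne of diyne A5 is followed by in-situ coupling (ZnCl2, Pd(PPh3)4) with iodotrienoate A6 to give tetraenynoate A7. In alkene geometry this road is superior: syn carbometalation and a retentive coupling fix the trisubstituted enyne alkene and its neighbour, whereas step 13 of the chosen plan is expected to give an E/Z mixture that must be equilibrated. Its costs are elsewhere. AlMe3 is incompatible with the acetate, so a silyl ether and a later exchange are needed. The ester of A7 must be reduced and reoxidised to the aldehyde. A5 and A6 each take several steps to make. The chosen plan sets against the better stereocontrol a two-step chain extension from purchasable C4 and C3 units that tolerates the acetate throughout.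

Key step: step 5

Assumption (enantioface rule): the Ti(OiPr)4–tartrate epoxidation is taken to follow its usual descriptor rule, L-(+)-tartrate giving the (2S) and D-(−)-tartrate the (2R) epoxy alcohols of achiral primary allylic alcohols; 6 belongs to the (2R) series, hence the D-(−) ester.

Assumption (availability): compounds 1, 10, 15, 18 and 20 are purchasable, and (dibromomethyl)tributylstannane is a known reagent made in one operation from CH2Br2, LiN(i-Pr)2 and Bu3SnCl.

## Route

Step 1
Reactants: 1 (4R,6R)-actinol [(4R,6R)-4-hydroxy-2,2,6-trimethylcyclohexan-1-one]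
Product: 2 (4R,6R)-4-[(tert-butyldimethylsilyl)oxy]-2,2,6-trimethylcyclohexan-1-one
Conditions: t-BuMe2SiCl, imidazole, DMF, rt
Reagents that add atoms: tert-butyldimethylsilyl chloride, CC(C)(C)[Si](C)(C)Cl
Why: Standard silylation of a secondary alcohol; imidazole does not epimerise the α-methyl centre, and the silyl ether withstands every step up to step 8.

Step 2
Reactants: 2 (4R,6R)-4-[(tert-butyldimethylsilyl)oxy]-2,2,6-trimethylcyclohexan-1-one
Product: 3 (4R)-4-[(tert-butyldimethylsilyl)oxy]-2,6,6-trimethylcyclohex-1-en-1-yl trifluoromethanesulfonate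
Conditions: LiN(i-Pr)2, THF, −78 to 0 °C; PhNTf2, 0 °C to rt
Reagents that add atoms: N-phenylbis(trifluoromethanesulfonimide), O=S(=O)(N(c1ccccc1)S(=O)(=O)C(F)(F)F)C(F)(F)F
Why: Enol triflate formation by O-sulfonylation of the lithium enolate; the ketone can enolise only toward C6 because the other α-carbon is quaternary, so a single tetrasubstituted triflate should form and the C6 centre is erased as intended.

Step 3
Reactants: 3 (4R)-4-[(tert-butyldimethylsilyl)oxy]-2,6,6-trimethylcyclohex-1-en-1-yl trifluoromethanesulfonate
Product: 4 methyl (4R)-4-[(tert-butyldimethylsilyl)oxy]-2,6,6-trimethylcyclohex-1-ene-1-carboxylate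
Conditions: Pd(OAc)2 (cat.), PPh3, CO (1 atm), Et3N, MeOH–DMF, 60 °C
Reagents that add atoms: carbon monoxide, [C-]#[O+]; methanol, CO
Why: Pd-catalysed methoxycarbonylation of a vinyl triflate (oxidative addition, CO insertion, methanolysis of the acyl complex); the buffered basic medium leaves the silyl ether intact.

Step 4
Reactants: 4 methyl (4R)-4-[(tert-butyldimethylsilyl)oxy]-2,6,6-trimethylcyclohex-1-ene-1-carboxylate
Product: 5 [(4R)-4-[(tert-butyldimethylsilyl)oxy]-2,6,6-trimethylcyclohex-1-en-1-yl]methanol
Conditions: i-Bu2AlH, CH2Cl2, −78 to 0 °C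
Reagents that add atoms: none
Why: 1,2-Reduction of an α,β-unsaturated ester to the allylic alcohol by an aluminium hydride; the hindered tetrasubstituted alkene is not reduced.

Step 5
Reactants: 5 [(4R)-4-[(tert-butyldimethylsilyl)oxy]-2,6,6-trimethylcyclohex-1-en-1-yl]methanol
Product: 6 [(1R,4S,6R)-4-[(tert-butyldimethylsilyl)oxy]-2,2,6-trimethyl-7-oxabicyclo[4.1.0]heptan-1-yl]methanol (oxirane anti to the silyloxy group)
Conditions: Ti(OiPr)4 (cat.), diethyl D-(−)-tartrate (cat.), t-BuOOH (decane), 4 Å MS, CH2Cl2, −20 °C
Reagents that add atoms: tert-butyl hydroperoxide, CC(C)(C)OO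
Why: Katsuki–Sharpless asymmetric epoxidation: the alkoxide of 5 and the hydroperoxide replace isopropoxide on the catalyst formed from Ti(OiPr)4 and the tartrate, and the distal peroxide oxygen is passed to the alkene in one concerted, suprafacial step that forms both C–O bonds. The closest known cases are the tartrate-controlled epoxidations of 1-cyclohexenylmethanols and of 4-oxygenated β-cyclogeraniols, which are tetrasubstituted like 5. The three-membered ring closes by simultaneous bonding of one oxygen to both alkene carbons (formally a 3-exo-tet attack of the π bond on the O–O bond), so it is necessarily cis-fused to the cyclohexane. C1 and C6, both fully substituted, are set together by the enantioface the catalyst selects: the D-(−) ester gives the (2R) series of epoxy alcohols, here (1R,6R), which places the oxygen opposite the C4 silyloxy group, whereas the L-(+) ester would be expected to give the syn epimer. Only diastereofacial selectivity is at stake, since 5 has a single alkene, and it is secured by the catalyst and not by the remote C4 centre, whose own bias is small. C4 is untouched and becomes 4S only through the change in substituent priorities. Coordination of the primary alcohol also accelerates the oxidation of this hindered alkene.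

Step 6
Reactants: 6 [(1R,4S,6R)-4-[(tert-butyldimethylsilyl)oxy]-2,2,6-trimethyl-7-oxabicyclo[4.1.0]heptan-1-yl]methanol
Product: 7 (1S,4S,6R)-4-[(tert-butyldimethylsilyl)oxy]-2,2,6-trimethyl-7-oxabicyclo[4.1.0]heptane-1-carbaldehyde
Conditions: (n-Pr)4N[RuO4] (cat.), NMO, 4 Å MS, CH2Cl2, rt
Reagents that add atoms: none
Why: Ley–Griffith oxidation of a primary alcohol under neutral conditions; the aldehyde has no α-hydrogen, so it cannot epimerise, and the oxirane is not exposed to acid.

Step 7
Reactants: 7 (1S,4S,6R)-4-[(tert-butyldimethylsilyl)oxy]-2,2,6-trimethyl-7-oxabicyclo[4.1.0]heptane-1-carbaldehyde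
Product: 8 tributyl{(E)-2-[(1S,4S,6R)-4-[(tert-butyldimethylsilyl)oxy]-2,2,6-trimethyl-7-oxabicyclo[4.1.0]heptan-1-yl]ethenyl}stannane
Conditions: Bu3SnCHBr2, CrCl2, LiI, THF–DMF, rt, dark
Reagents that add atoms: (dibromomethyl)tributylstannane, CCCC[Sn](CCCC)(CCCC)C(Br)Br
Why: Takai-type olefination with the geminal dichromium reagent generated from Bu3SnCHBr2 and CrCl2; addition to the non-enolisable aldehyde and anti elimination should give the (E)-alkenylstannane directly, with no alkyne intermediate.

Step 8
Reactants: 8 tributyl{(E)-2-[(1S,4S,6R)-4-[(tert-butyldimethylsilyl)oxy]-2,2,6-trimethyl-7-oxabicyclo[4.1.0]heptan-1-yl]ethenyl}stannane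
Product: 9 (1R,3S,6S)-1,5,5-trimethyl-6-[(E)-2-(tributylstannyl)ethenyl]-7-oxabicyclo[4.1.0]heptan-3-ol
Conditions: n-Bu4NF, THF, rt
Reagents that add atoms: none
Why: Fluoride cleavage of a silyl ether; vinylstannane and oxirane are stable to fluoride, and the deprotection is done here because no acetate is yet present.

Step 9
Reactants: 3 (4R)-4-[(tert-butyldimethylsilyl)oxy]-2,6,6-trimethylcyclohex-1-en-1-yl trifluoromethanesulfonate; 10 (E)-3-methylpent-2-en-4-yn-1-ol
Product: 11 (2E)-5-[(4R)-4-[(tert-butyldimethylsilyl)oxy]-2,6,6-trimethylcyclohex-1-en-1-yl]-3-methylpent-2-en-4-yn-1-ol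
Conditions: Pd(PPh3)4 (cat.), CuI (cat.), i-Pr2NH, DMF, rt
Reagents that add atoms: none
Why: Sonogashira coupling of a vinyl triflate with a terminal alkyne; the free primary alcohol is tolerated and the E geometry of the trisubstituted alkene is carried over from 10.

Step 10
Reactants: 11 (2E)-5-[(4R)-4-[(tert-butyldimethylsilyl)oxy]-2,6,6-trimethylcyclohex-1-en-1-yl]-3-methylpent-2-en-4-yn-1-ol
Product: 12 (1R)-4-[(3E)-5-hydroxy-3-methylpent-3-en-1-yn-1-yl]-3,5,5-trimethylcyclohex-3-en-1-ol
Conditions: n-Bu4NF, THF, rt
Reagents that add atoms: none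
Why: Fluoride desilylation; nothing else in 11 reacts with fluoride.

Step 11
Reactants: 12 (1R)-4-[(3E)-5-hydroxy-3-methylpent-3-en-1-yn-1-yl]-3,5,5-trimethylcyclohex-3-en-1-ol
Product: 13 {(2E)-5-[(4R)-4-hydroxy-2,6,6-trimethylcyclohex-1-en-1-yl]-3-methylpent-2-en-4-yn-1-yl}triphenylphosphonium bromide
Conditions: PPh3·HBr, MeOH, rt
Reagents that add atoms: triphenylphosphine hydrobromide, Br.c1ccc(cc1)P(c1ccccc1)c1ccccc1
Why: Acid-promoted allylic substitution (SN1-type) of the primary allylic alcohol by PPh3, the classical route to polyene Wittig salts; the homoallylic ring alcohol cannot ionise, and attack at the primary terminus of the allyl cation gives the conjugated E salt.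

Step 12
Reactants: 13 {(2E)-5-[(4R)-4-hydroxy-2,6,6-trimethylcyclohex-1-en-1-yl]-3-methylpent-2-en-4-yn-1-yl}triphenylphosphonium bromide
Product: 14 {(2E)-5-[(4R)-4-acetoxy-2,6,6-trimethylcyclohex-1-en-1-yl]-3-methylpent-2-en-4-yn-1-yl}triphenylphosphonium bromide
Conditions: Ac2O, pyridine, DMAP (cat.), CH2Cl2, rt
Reagents that add atoms: acetic anhydride, CC(=O)OC(C)=O
Why: Acylation of the only remaining hydroxyl with retention at the carbinol carbon; the phosphonium salt is inert to Ac2O and pyridine.

Step 13
Reactants: 14 {(2E)-5-[(4R)-4-acetoxy-2,6,6-trimethylcyclohex-1-en-1-yl]-3-methylpent-2-en-4-yn-1-yl}triphenylphosphonium bromide; 15 fumaraldehyde mono(dimethyl acetal) [(2E)-4,4-dimethoxybut-2-enal]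
Product: 17 (1R)-4-[(3E,5E,7E)-3-methyl-9-oxonona-3,5,7-trien-1-yn-1-yl]-3,5,5-trimethylcyclohex-3-en-1-yl acetate, via trienynal dimethyl acetal 16 (not isolated)
Conditions: NaN(SiMe3)2 (1 equiv), THF, −78 to 0 °C; then TsOH·H2O (cat.), acetone–H2O, rt; then I2 (cat.), CH2Cl2, rt
Reagents that add atoms: water, O
Why: Wittig olefination with a semi-stabilised allylic ylide, followed by acid hydrolysis of the acetal; one equivalent of amide base deprotonates the phosphonium salt far faster than the acetate. The new disubstituted alkene is expected as an E/Z mixture, which catalytic iodine should equilibrate to the all-E trienynal.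

Step 14
Reactants: 17 (1R)-4-[(3E,5E,7E)-3-methyl-9-oxonona-3,5,7-trien-1-yn-1-yl]-3,5,5-trimethylcyclohex-3-en-1-yl acetate; 18 2-(triphenylphosphoranylidene)propanal
Product: 19 (1R)-4-[(3E,5E,7E,9E)-3,10-dimethyl-11-oxoundeca-3,5,7,9-tetraen-1-yn-1-yl]-3,5,5-trimethylcyclohex-3-en-1-yl acetate
Conditions: toluene, 60 °C, dark
Reagents that add atoms: none
Why: Wittig reaction of a stabilised formyl ylide, which should give the (E)-trisubstituted enal; the α-methyl enal product is less electrophilic than 17, so a second homologation should not compete.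

Step 15
Reactants: 19 (1R)-4-[(3E,5E,7E,9E)-3,10-dimethyl-11-oxoundeca-3,5,7,9-tetraen-1-yn-1-yl]-3,5,5-trimethylcyclohex-3-en-1-yl acetate; 20 3-bromofuran-2(5H)-one
Product: 23 (1R)-4-[(3E,5E,7E,9E,11Z)-11-(4-bromo-5-oxofuran-2(5H)-ylidene)-3,10-dimethylundeca-3,5,7,9-tetraen-1-yn-1-yl]-3,5,5-trimethylcyclohex-3-en-1-yl acetate, via 3-bromo-2-silyloxyfuran 21 (not isolated), via silylated aldol adduct 22 (not isolated)
Conditions: t-BuMe2SiOTf, i-Pr2NEt, CH2Cl2, −78 °C to rt; then DBU, rt
Reagents that add atoms: none
Why: One-pot vinylogous Mukaiyama aldol–elimination: silyl triflate and amine convert 20 into silyloxyfuran 21, which adds through C5 to the silyl-activated aldehyde; DBU then removes the acidic C5 hydrogen and expels silanolate (E1cB). The Z alkylidene lactone is the thermodynamically preferred isomer, and the 3-bromo substituent reinforces that preference.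

Step 16
Reactants: 23 (1R)-4-[(3E,5E,7E,9E,11Z)-11-(4-bromo-5-oxofuran-2(5H)-ylidene)-3,10-dimethylundeca-3,5,7,9-tetraen-1-yn-1-yl]-3,5,5-trimethylcyclohex-3-en-1-yl acetate; 9 (1R,3S,6S)-1,5,5-trimethyl-6-[(E)-2-(tributylstannyl)ethenyl]-7-oxabicyclo[4.1.0]heptan-3-ol
Product: 24 pyrrhoxanthin
Conditions: Pd2(dba)3 (cat.), AsPh3, NMP, 40 °C, dark
Reagents that add atoms: none
Why: Stille coupling of an alkenyl bromide with an alkenylstannane, with retention of both alkene geometries; the neutral conditions tolerate the free alcohol, the acetate and the oxirane, and oxidative addition into the electron-poor C–Br bond should outrun any ionisation of the hindered vinyl oxirane.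

## Compound list

1 | (4R,6R)-actinol, (4R,6R)-4-hydroxy-2,2,6-trimethylcyclohexan-1-one | O[C@@H]1C[C@@H](C)C(=O)C(C)(C)C1 | starting material
2 | (4R,6R)-4-[(tert-butyldimethylsilyl)oxy]-2,2,6-trimethylcyclohexan-1-one | CC(C)(C)[Si](C)(C)O[C@@H]1C[C@@H](C)C(=O)C(C)(C)C1 | intermediate
3 | (4R)-4-[(tert-butyldimethylsilyl)oxy]-2,6,6-trimethylcyclohex-1-en-1-yl trifluoromethanesulfonate | FC(F)(F)S(=O)(=O)OC1=C(C)C[C@@H](O[Si](C)(C)C(C)(C)C)CC1(C)C | intermediate
4 | methyl (4R)-4-[(tert-butyldimethylsilyl)oxy]-2,6,6-trimethylcyclohex-1-ene-1-carboxylate | COC(=O)C1=C(C)C[C@@H](O[Si](C)(C)C(C)(C)C)CC1(C)C | intermediate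
5 | [(4R)-4-[(tert-butyldimethylsilyl)oxy]-2,6,6-trimethylcyclohex-1-en-1-yl]methanol | OCC1=C(C)C[C@@H](O[Si](C)(C)C(C)(C)C)CC1(C)C | intermediate
6 | [(1R,4S,6R)-4-[(tert-butyldimethylsilyl)oxy]-2,2,6-trimethyl-7-oxabicyclo[4.1.0]heptan-1-yl]methanol | OC[C@@]12O[C@]1(C)C[C@@H](O[Si](C)(C)C(C)(C)C)CC2(C)C | intermediate
7 | (1S,4S,6R)-4-[(tert-butyldimethylsilyl)oxy]-2,2,6-trimethyl-7-oxabicyclo[4.1.0]heptane-1-carbaldehyde | O=C[C@@]12O[C@]1(C)C[C@@H](O[Si](C)(C)C(C)(C)C)CC2(C)C | intermediate
8 | tributyl{(E)-2-[(1S,4S,6R)-4-[(tert-butyldimethylsilyl)oxy]-2,2,6-trimethyl-7-oxabicyclo[4.1.0]heptan-1-yl]ethenyl}stannane | CCCC[Sn](CCCC)(CCCC)/C=C/[C@@]12O[C@]1(C)C[C@@H](O[Si](C)(C)C(C)(C)C)CC2(C)C | intermediate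
9 | (1R,3S,6S)-1,5,5-trimethyl-6-[(E)-2-(tributylstannyl)ethenyl]-7-oxabicyclo[4.1.0]heptan-3-ol | CCCC[Sn](CCCC)(CCCC)/C=C/[C@@]12O[C@]1(C)C[C@@H](O)CC2(C)C | intermediate
10 | (E)-3-methylpent-2-en-4-yn-1-ol | C#C/C(C)=C/CO | starting material
11 | (2E)-5-[(4R)-4-[(tert-butyldimethylsilyl)oxy]-2,6,6-trimethylcyclohex-1-en-1-yl]-3-methylpent-2-en-4-yn-1-ol | CC(C)(C)[Si](C)(C)O[C@@H]1CC(C)=C(C#C/C(C)=C/CO)C(C)(C)C1 | intermediate
12 | (1R)-4-[(3E)-5-hydroxy-3-methylpent-3-en-1-yn-1-yl]-3,5,5-trimethylcyclohex-3-en-1-ol | O[C@@H]1CC(C)=C(C#C/C(C)=C/CO)C(C)(C)C1 | intermediate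
13 | {(2E)-5-[(4R)-4-hydroxy-2,6,6-trimethylcyclohex-1-en-1-yl]-3-methylpent-2-en-4-yn-1-yl}triphenylphosphonium bromide | O[C@@H]1CC(C)=C(C#C/C(C)=C/C[P+](c2ccccc2)(c2ccccc2)c2ccccc2)C(C)(C)C1.[Br-] | intermediate
14 | {(2E)-5-[(4R)-4-acetoxy-2,6,6-trimethylcyclohex-1-en-1-yl]-3-methylpent-2-en-4-yn-1-yl}triphenylphosphonium bromide | CC(=O)O[C@@H]1CC(C)=C(C#C/C(C)=C/C[P+](c2ccccc2)(c2ccccc2)c2ccccc2)C(C)(C)C1.[Br-] | intermediate
15 | fumaraldehyde mono(dimethyl acetal), (2E)-4,4-dimethoxybut-2-enal | COC(OC)/C=C/C=O | starting material
16 | (1R)-4-[(3E,5E,7E)-9,9-dimethoxy-3-methylnona-3,5,7-trien-1-yn-1-yl]-3,5,5-trimethylcyclohex-3-en-1-yl acetate (formed as an E/Z mixture at the new alkene) | CC(=O)O[C@@H]1CC(C)=C(C#C/C(C)=C/C=C/C=C/C(OC)OC)C(C)(C)C1 | intermediate (not isolated)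
17 | (1R)-4-[(3E,5E,7E)-3-methyl-9-oxonona-3,5,7-trien-1-yn-1-yl]-3,5,5-trimethylcyclohex-3-en-1-yl acetate | CC(=O)O[C@@H]1CC(C)=C(C#C/C(C)=C/C=C/C=C/C=O)C(C)(C)C1 | intermediate
18 | 2-(triphenylphosphoranylidene)propanal | CC(C=O)=P(c1ccccc1)(c1ccccc1)c1ccccc1 | starting material
19 | (1R)-4-[(3E,5E,7E,9E)-3,10-dimethyl-11-oxoundeca-3,5,7,9-tetraen-1-yn-1-yl]-3,5,5-trimethylcyclohex-3-en-1-yl acetate | CC(=O)O[C@@H]1CC(C)=C(C#C/C(C)=C/C=C/C=C/C=C(C)/C=O)C(C)(C)C1 | intermediate
20 | 3-bromofuran-2(5H)-one | O=C1OCC=C1Br | starting material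
21 | [(3-bromofuran-2-yl)oxy](tert-butyl)dimethylsilane | CC(C)(C)[Si](C)(C)Oc1occc1Br | intermediate (not isolated)
22 | (1R)-4-[(3E,5E,7E,9E)-11-(4-bromo-5-oxo-2,5-dihydrofuran-2-yl)-11-[(tert-butyldimethylsilyl)oxy]-3,10-dimethylundeca-3,5,7,9-tetraen-1-yn-1-yl]-3,5,5-trimethylcyclohex-3-en-1-yl acetate (mixture of diastereomers at the two new centres) | CC(=O)O[C@@H]1CC(C)=C(C#C/C(C)=C/C=C/C=C/C=C(C)/C(O[Si](C)(C)C(C)(C)C)C2OC(=O)C(Br)=C2)C(C)(C)C1 | intermediate (not isolated)
23 | (1R)-4-[(3E,5E,7E,9E,11Z)-11-(4-bromo-5-oxofuran-2(5H)-ylidene)-3,10-dimethylundeca-3,5,7,9-tetraen-1-yn-1-yl]-3,5,5-trimethylcyclohex-3-en-1-yl acetate | CC(=O)O[C@@H]1CC(C)=C(C#C/C(C)=C/C=C/C=C/C=C(C)/C=C2C=C(Br)C(=O)O/2)C(C)(C)C1 | intermediate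
24 | pyrrhoxanthin | CC(=O)O[C@@H]1CC(C)=C(C#C/C(C)=C/C=C/C=C/C=C(C)/C=C2C=C(/C=C/[C@@]34O[C@]3(C)C[C@@H](O)CC4(C)C)C(=O)O/2)C(C)(C)C1 | target

## Step count and risks

Total: 16 steps. Longest linear sequence: 10 steps (steps 1, 2, 9, 10, 11, 12, 13, 14, 15, 16); the ring C branch is 9 steps (1 to 8, then 16).

**Step 5 (key step).** Turnover on the hindered tetrasubstituted alkene may be slow. Facial discrimination may also be incomplete if catalyst control and the small intrinsic bias of the C4 centre oppose each other. Because the antipodal tartrate leads to the other epimer, the sense of oxygen delivery should be confirmed on 6 by NOE before material is committed. The fallback gives up ligand control. Setting out from 5, peracid epoxidation (mCPBA, NaHCO3, CH2Cl2, 0 °C) should give both epoxy alcohols under substrate control. Compound 6 is then separated by chromatography from the syn epoxy alcohol F1, and the route is rejoined at 6.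

**Step 7.** Divalent chromium may open the α,β-epoxy aldehyde reductively, the Lewis-acidic chromium salts may rearrange the oxirane before olefination, and E selectivity may erode. The fallback goes through an alkyne. Setting out from 7, Ohira–Bestmann homologation (dimethyl (1-diazo-2-oxopropyl)phosphonate, K2CO3, MeOH) gives the ethynyl oxirane F2. Syn hydrostannylation with Bu3SnH and PdCl2(PPh3)2 (THF, 0 °C) follows; the quaternary propargylic carbon should steer tin to the terminal position, and the route returns at 8.

**Step 13.** The semi-stabilised ylide may give poor E selectivity, the iodine equilibration may be incomplete or may scramble the trisubstituted enyne alkene, and some acetate may be lost to base. The fallback reverses the roles so that each new alkene comes from a stabilised ylide. Setting out from 12, MnO2 (CH2Cl2, rt) oxidises only the primary allylic alcohol to the hydroxy enynal F3. Ac2O and pyridine give the acetoxy enynal F4. A Wittig reaction with Ph3P=CHCHO gives the acetoxy dienynal F5, and a second Wittig reaction with the same ylide returns the route at 17.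

**Step 15.** Attack may occur through C3 instead of C5 of the silyloxyfuran, the silyl triflate may polymerise or add conjugatively to the polyenal, elimination may be incomplete, or the E-alkylidene isomer may form. The fallback separates the two events. Setting out from 19 and 20, silyloxyfuran 21 is prepared and isolated on its own. A BF3·OEt2-promoted vinylogous Mukaiyama aldol addition at −78 °C gives the hydroxy butenolide F6. This is converted (MsCl, Et3N) into the mesylate F7 and eliminated with DBU, returning at 23.

**Step 16.** Protodestannylation or homocoupling may compete, the catalyst may cause Z/E stereomutation of the polyene or ionise the vinyl oxirane, and tin residues may be hard to remove from the sensitive final pigment. The fallback changes the order of bond formation. Setting out from 8 and 20, a Stille coupling (Pd2(dba)3, AsPh3, NMP) gives the epoxy vinyl butenolide F8. The one-pot silyl triflate/amine, then DBU condensation with 19 gives O-silyl pyrrhoxanthin F9. Buffered fluoride (n-Bu4NF, AcOH, THF, 0 °C to rt) then returns at 24.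

## Further compounds

F1 | step 5 | [(1S,4S,6S)-4-[(tert-butyldimethylsilyl)oxy]-2,2,6-trimethyl-7-oxabicyclo[4.1.0]heptan-1-yl]methanol (syn epoxy alcohol) | OC[C@]12O[C@@]1(C)C[C@@H](O[Si](C)(C)C(C)(C)C)CC2(C)C
F2 | step 7 | (1R,4S,6R)-4-[(tert-butyldimethylsilyl)oxy]-1-ethynyl-2,2,6-trimethyl-7-oxabicyclo[4.1.0]heptane | C#C[C@@]12O[C@]1(C)C[C@@H](O[Si](C)(C)C(C)(C)C)CC2(C)C
F3 | step 13 | (2E)-5-[(4R)-4-hydroxy-2,6,6-trimethylcyclohex-1-en-1-yl]-3-methylpent-2-en-4-ynal | O[C@@H]1CC(C)=C(C#C/C(C)=C/C=O)C(C)(C)C1
F4 | step 13 | (1R)-3,5,5-trimethyl-4-[(3E)-3-methyl-5-oxopent-3-en-1-yn-1-yl]cyclohex-3-en-1-yl acetate | CC(=O)O[C@@H]1CC(C)=C(C#C/C(C)=C/C=O)C(C)(C)C1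
F5 | step 13 | (1R)-3,5,5-trimethyl-4-[(3E,5E)-3-methyl-7-oxohepta-3,5-dien-1-yn-1-yl]cyclohex-3-en-1-yl acetate | CC(=O)O[C@@H]1CC(C)=C(C#C/C(C)=C/C=C/C=O)C(C)(C)C1
F6 | step 15 | (1R)-4-[(3E,5E,7E,9E)-11-(4-bromo-5-oxo-2,5-dihydrofuran-2-yl)-11-hydroxy-3,10-dimethylundeca-3,5,7,9-tetraen-1-yn-1-yl]-3,5,5-trimethylcyclohex-3-en-1-yl acetate (diastereomer mixture) | CC(=O)O[C@@H]1CC(C)=C(C#C/C(C)=C/C=C/C=C/C=C(C)/C(O)C2OC(=O)C(Br)=C2)C(C)(C)C1
F7 | step 15 | methanesulfonate of F6 (diastereomer mixture) | CC(=O)O[C@@H]1CC(C)=C(C#C/C(C)=C/C=C/C=C/C=C(C)/C(OS(C)(=O)=O)C2OC(=O)C(Br)=C2)C(C)(C)C1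
F8 | step 16 | 3-{(E)-2-[(1S,4S,6R)-4-[(tert-butyldimethylsilyl)oxy]-2,2,6-trimethyl-7-oxabicyclo[4.1.0]heptan-1-yl]ethenyl}furan-2(5H)-one | O=C1OCC=C1/C=C/[C@@]23O[C@]2(C)C[C@@H](O[Si](C)(C)C(C)(C)C)CC3(C)C
F9 | step 16 | O-(tert-butyldimethylsilyl)pyrrhoxanthin | CC(=O)O[C@@H]1CC(C)=C(C#C/C(C)=C/C=C/C=C/C=C(C)/C=C2C=C(/C=C/[C@@]34O[C@]3(C)C[C@@H](O[Si](C)(C)C(C)(C)C)CC4(C)C)C(=O)O/2)C(C)(C)C1
A1 | alternative 1 | 2-trimethylsilylfuran carrying the epoxy vinyl arm at C3 and the iodoalkenyl arm at C5 | C[Si](C)(C)c1oc(C/C(C)=C/I)cc1/C=C/[C@@]12O[C@]1(C)C[C@@H](O[Si](CC)(CC)CC)CC2(C)C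
A2 | alternative 1 | γ-hydroxybutenolide (hemiketal carbon as a mixture) | O=C1OC(O)(C/C(C)=C/I)C=C1/C=C/[C@@]23O[C@]2(C)C[C@@H](O[Si](CC)(CC)CC)CC3(C)C
A3 | alternative 2 | (Z)-β-iodoenone with epoxy vinyl and silyloxy alkenyl arms | CC(C)(C)[Si](C)(C)OC/C=C(C)/CC(=O)/C=C(I)/C=C/[C@@]12O[C@]1(C)C[C@@H](O)CC2(C)C
A4 | alternative 2 | epoxy-vinyl (Z)-alkylidenebutenolide with silyloxy dienyl arm | CC(C)(C)[Si](C)(C)OC/C=C(C)/C=C1C=C(/C=C/[C@@]23O[C@]2(C)C[C@@H](O)CC3(C)C)C(=O)O/1
A5 | alternative 3 | ring A 1,3-diyne, (4R)-4-[(tert-butyldimethylsilyl)oxy]-1-(buta-1,3-diyn-1-yl)-2,6,6-trimethylcyclohex-1-ene | C#CC#CC1=C(C)C[C@@H](O[Si](C)(C)C(C)(C)C)CC1(C)C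
A6 | alternative 3 | ethyl (2E,4E,6E)-7-iodo-2-methylhepta-2,4,6-trienoate | CCOC(=O)/C(C)=C/C=C/C=C/I
A7 | alternative 3 | ring A tetraenynoate | CC(C)(C)[Si](C)(C)O[C@@H]1CC(C)=C(C#C/C(C)=C/C=C/C=C/C=C(C)/C(=O)OCC)C(C)(C)C1
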